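**Retrosynthetic overview**

1. The target is (3S)-6-geranyl-7,4'-dihydroxy-2'-methoxyisoflavanone; the last operation is buffered fluoride removal of two TIPS ethers from the ring-closed (3S)-ketone, so no base meets C3 after it is set.
2. Key disconnection O1–C2 of ring C: an organocatalytic 6-endo oxa-Michael ring closure with enantioselective protonation at C3 of an achiral ortho-hydroxyaryl α-aryl vinyl ketone. The enabling feature is the phenol oxygen on C8a of ring A (the future O1), which sits ortho to the C4 ketone and six atoms from the exocyclic methylene carbon (the future C2), with C3 as the enolate carbon that takes the proton.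
3. C3–C4 disconnection of the enone: a 1-arylvinyllithium made from the ring B acetophenone (Shapiro reaction) adds to the ring A salicylaldehyde, and MnO2 gives the enone.
4. C6–geranyl disconnection on ring A: Stille coupling of the 4-O-TIPS ether of 5-bromo-2,4-dihydroxybenzaldehyde with geranyltributylstannane; the chelated 2-OH is never protected.
5. Ring order: rings A and B are bought as arenes; ring C is the only ring formed, in step 8.

Key step: step 8

Assumption: the facial sense of proton delivery by the cinchona squaramide cannot be predicted with confidence; the pseudoenantiomer, quinine- or quinidine-derived, that delivers the (3S) series is fixed in a first screen and the route is written for it.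

**Route**

Step 1
Reactants: 1 5-bromo-2,4-dihydroxybenzaldehyde
Product: 2 5-bromo-2-hydroxy-4-[(triisopropylsilyl)oxy]benzaldehyde
Conditions: TIPSCl (1.05 equiv), imidazole (2.2 equiv), DMF, 0 °C
Reagents that add atoms: triisopropylsilyl chloride, CC(C)[Si](Cl)(C(C)C)C(C)C
Why: Phenol O-silylation: the 2-OH is tied up in its hydrogen bond to the aldehyde carbonyl, so that only the free, more acidic 4-OH should be silylated.

Step 2
Reactants: 3 geranyl chloride [(2E)-1-chloro-3,7-dimethylocta-2,6-diene]
Product: 4 geranyltributylstannane (tributyl[(2E)-3,7-dimethylocta-2,6-dien-1-yl]stannane)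
Conditions: Bu3SnH, LiN(i-Pr)2 (LDA), THF, 0 °C; then 3, −78 °C to 0 °C
Reagents that add atoms: tributyltin hydride, CCCC[SnH](CCCC)CCCC
Why: Alkylation of a stannyl anion (SN2): tributylstannyllithium, made in the flask, should displace the primary allylic chloride at the unsubstituted carbon and leave the (2E)-alkene unchanged.

Step 3
Reactants: 2 5-bromo-2-hydroxy-4-[(triisopropylsilyl)oxy]benzaldehyde, 4 geranyltributylstannane
Product: 5 5-[(2E)-3,7-dimethylocta-2,6-dien-1-yl]-2-hydroxy-4-[(triisopropylsilyl)oxy]benzaldehyde
Conditions: Pd(PPh3)4 (5 mol%), DMF, 90 °C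
Reagents that add atoms: none
Why: Stille coupling: oxidative addition of zerovalent palladium into the C–Br bond, transmetalation of the allylstannane and reductive elimination at its unsubstituted terminus should give the linear (E)-geranyl arene under neutral conditions that the silyl ether, the aldehyde and the chelated phenol tolerate.

Step 4
Reactants: 6 1-(4-hydroxy-2-methoxyphenyl)ethan-1-one
Product: 7 1-{2-methoxy-4-[(triisopropylsilyl)oxy]phenyl}ethan-1-one
Conditions: TIPSCl, imidazole, DMF, rt
Reagents that add atoms: triisopropylsilyl chloride, CC(C)[Si](Cl)(C(C)C)C(C)C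
Why: Phenol O-silylation of the only hydroxyl group, which blocks the 4'-oxygen through the organolithium and amine-catalysed steps and is removed by fluoride at the end.

Step 5
Reactants: 7 1-{2-methoxy-4-[(triisopropylsilyl)oxy]phenyl}ethan-1-one
Product: 8 2,4,6-triisopropylbenzenesulfonyl hydrazone of ketone 7
Conditions: 2,4,6-triisopropylbenzenesulfonyl hydrazide (1.05 equiv), cat HCl, THF, rt
Reagents that add atoms: 2,4,6-triisopropylbenzenesulfonyl hydrazide, NNS(=O)(=O)c1c(C(C)C)cc(C(C)C)cc1C(C)C
Why: Condensation of the methyl ketone with the sulfonyl hydrazide (hydrazone formation) installs the leaving groups for the Shapiro reaction, the bulky triisopropylphenyl group preventing ortho-lithiation of the sulfonyl arene.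

Step 6
Reactants: 8 2,4,6-triisopropylbenzenesulfonyl hydrazone of ketone 7, 5 5-[(2E)-3,7-dimethylocta-2,6-dien-1-yl]-2-hydroxy-4-[(triisopropylsilyl)oxy]benzaldehyde
Product: 11 racemic 1-{5-[(2E)-3,7-dimethylocta-2,6-dien-1-yl]-2-hydroxy-4-[(triisopropylsilyl)oxy]phenyl}-2-{2-methoxy-4-[(triisopropylsilyl)oxy]phenyl}prop-2-en-1-ol, via vinyllithium 9 (not isolated), via sodium phenoxide 10 (not isolated)
Conditions: 8 (1.3 equiv), n-BuLi (2.1 equiv per 8), THF, −78 °C then 0 °C; separately 5, NaH (1.05 equiv), THF, 0 °C; combined at −78 °C; aq NH4Cl; crude product used directly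
Reagents that add atoms: none
Why: Shapiro reaction and 1,2-addition: double deprotonation of 8 with loss of sulfinate and N2 should give the 1-arylvinyllithium 9 regiospecifically, which adds to the aldehyde of 10, whose phenol is masked as the sodium salt so that no vinyllithium is quenched; the new carbinol centre is racemic and is removed in step 7.

Step 7
Reactants: 11 racemic allylic alcohol
Product: 12 1-{5-[(2E)-3,7-dimethylocta-2,6-dien-1-yl]-2-hydroxy-4-[(triisopropylsilyl)oxy]phenyl}-2-{2-methoxy-4-[(triisopropylsilyl)oxy]phenyl}prop-2-en-1-one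
Conditions: activated MnO2 (15 equiv), CH2Cl2, rt; filtration through Celite, no base, used promptly
Reagents that add atoms: none
Why: MnO2 oxidation of an allylic and benzylic alcohol under neutral, base-free conditions, which should leave the silyl ethers, the geranyl alkenes and the phenol alone and deliver the enone as its O–H···O=C chelate, a form that does not close the ring without base.

Step 8
Reactants: 12 ortho-hydroxyaryl α-aryl vinyl ketone
Product: 14 (3S)-6-[(2E)-3,7-dimethylocta-2,6-dien-1-yl]-3-{2-methoxy-4-[(triisopropylsilyl)oxy]phenyl}-7-[(triisopropylsilyl)oxy]-2,3-dihydro-4H-chromen-4-one, via enolate 13 (not isolated)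
Conditions: quinine- or quinidine-derived squaramide catalyst [squaramide of the 9-amino-9-deoxy-epi-alkaloid and 3,5-bis(trifluoromethyl)aniline] (5 mol%, the pseudoenantiomer giving the 3S ketone), toluene, −40 °C; cold filtration through silica gel
Reagents that add atoms: none
Why: Proposed new method: the quinuclidine nitrogen of the bifunctional catalyst takes the proton of the chelated 2-OH of ring A while the squaramide N–H pair binds the C4 carbonyl, the phenoxide oxygen (the future O1 on C8a) adds to the unsubstituted methylene terminus (the future C2) of the α-aryl enone, and the catalyst-bound enolate 13 is then protonated at C3 by the quinuclidinium N–H inside the ion pair. The closest known reaction types are the cinchona thiourea- or squaramide-catalysed intramolecular oxa-Michael cyclisation of ortho-hydroxyaryl enones to chromanones and flavanones, and the bifunctional-catalyst hetero-Michael addition with enantioselective protonation of α-substituted acrylic acid derivatives and α-substituted vinyl ketones; their merger into an O1–C2 ring closure that sets a tertiary α-aryl ketone centre has not been shown for isoflavanones. Ring C closes in a 6-endo-trig mode. The only new stereocentre, C3, is set under catalyst control by face-selective proton transfer to the planar enolate, whose two faces are differentiated in the squaramide pocket by the ortho-methoxyaryl group on C3 and the plane of ring A, with the face chosen by the catalyst pseudoenantiomer. The step needs chemoselectivity for the 2-OH, which the TIPS ethers on the other two phenols and the six-membered reach secure; it needs the absence of an uncatalysed racemic closure, which the O–H···O=C4 chelate secures by holding the neutral phenol away from C2; and it needs survival of the kinetic product, which the several pKa units between the phenol O–H and the C3–H, the weak amine base, the non-polar solvent and the low temperature should secure.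

Step 9
Reactants: 14 (3S)-bis(TIPS ether)
Product: 15 (3S)-6-[(2E)-3,7-dimethylocta-2,6-dien-1-yl]-7-hydroxy-3-(4-hydroxy-2-methoxyphenyl)-2,3-dihydro-4H-chromen-4-one
Conditions: HF·pyridine, pyridine, THF, 0 °C to rt
Reagents that add atoms: none
Why: Fluoride-mediated cleavage of both aryl silyl ethers (desilylation) in a pyridine-buffered, weakly acidic medium, in which neither enolisation at C3 nor acid-promoted reaction of the geranyl alkenes is expected, so that the (3S) configuration should survive.

**Compound list**

1 | 5-bromo-2,4-dihydroxybenzaldehyde | O=Cc1cc(Br)c(O)cc1O | starting material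
2 | 5-bromo-2-hydroxy-4-[(triisopropylsilyl)oxy]benzaldehyde | O=Cc1cc(Br)c(O[Si](C(C)C)(C(C)C)C(C)C)cc1O | intermediate
3 | geranyl chloride, (2E)-1-chloro-3,7-dimethylocta-2,6-diene | ClC/C=C(\C)CCC=C(C)C | starting material
4 | geranyltributylstannane, tributyl[(2E)-3,7-dimethylocta-2,6-dien-1-yl]stannane | CCCC[Sn](CCCC)(CCCC)C/C=C(\C)CCC=C(C)C | intermediate
5 | 5-[(2E)-3,7-dimethylocta-2,6-dien-1-yl]-2-hydroxy-4-[(triisopropylsilyl)oxy]benzaldehyde | O=Cc1cc(C/C=C(\C)CCC=C(C)C)c(O[Si](C(C)C)(C(C)C)C(C)C)cc1O | intermediate
6 | 1-(4-hydroxy-2-methoxyphenyl)ethan-1-one | CC(=O)c1ccc(O)cc1OC | starting material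
7 | 1-{2-methoxy-4-[(triisopropylsilyl)oxy]phenyl}ethan-1-one | CC(=O)c1ccc(O[Si](C(C)C)(C(C)C)C(C)C)cc1OC | intermediate
8 | 2,4,6-triisopropylbenzenesulfonyl hydrazone of 7 (C=N geometry immaterial) | CC(=NNS(=O)(=O)c1c(C(C)C)cc(C(C)C)cc1C(C)C)c1ccc(O[Si](C(C)C)(C(C)C)C(C)C)cc1OC | intermediate
9 | 1-{2-methoxy-4-[(triisopropylsilyl)oxy]phenyl}vinyllithium | [Li]C(=C)c1ccc(O[Si](C(C)C)(C(C)C)C(C)C)cc1OC | intermediate (not isolated)
10 | sodium phenoxide of aldehyde 5 | [Na+].[O-]c1cc(O[Si](C(C)C)(C(C)C)C(C)C)c(C/C=C(\C)CCC=C(C)C)cc1C=O | intermediate (not isolated)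
11 | racemic 1-{5-geranyl-2-hydroxy-4-[(triisopropylsilyl)oxy]phenyl}-2-{2-methoxy-4-[(triisopropylsilyl)oxy]phenyl}prop-2-en-1-ol | C=C(c1ccc(O[Si](C(C)C)(C(C)C)C(C)C)cc1OC)C(O)c1cc(C/C=C(\C)CCC=C(C)C)c(O[Si](C(C)C)(C(C)C)C(C)C)cc1O | intermediate
12 | 1-{5-geranyl-2-hydroxy-4-[(triisopropylsilyl)oxy]phenyl}-2-{2-methoxy-4-[(triisopropylsilyl)oxy]phenyl}prop-2-en-1-one | C=C(c1ccc(O[Si](C(C)C)(C(C)C)C(C)C)cc1OC)C(=O)c1cc(C/C=C(\C)CCC=C(C)C)c(O[Si](C(C)C)(C(C)C)C(C)C)cc1O | intermediate
13 | catalyst-bound enolate of 14, drawn as the neutral enol 6-geranyl-3-{2-methoxy-4-[(triisopropylsilyl)oxy]phenyl}-7-[(triisopropylsilyl)oxy]-2H-chromen-4-ol | COc1cc(O[Si](C(C)C)(C(C)C)C(C)C)ccc1C1=C(O)c2cc(C/C=C(\C)CCC=C(C)C)c(O[Si](C(C)C)(C(C)C)C(C)C)cc2OC1 | intermediate (not isolated)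
14 | (3S)-6-geranyl-3-{2-methoxy-4-[(triisopropylsilyl)oxy]phenyl}-7-[(triisopropylsilyl)oxy]-2,3-dihydro-4H-chromen-4-one | COc1cc(O[Si](C(C)C)(C(C)C)C(C)C)ccc1[C@H]1COc2cc(O[Si](C(C)C)(C(C)C)C(C)C)c(C/C=C(\C)CCC=C(C)C)cc2C1=O | intermediate
15 | (3S)-6-[(2E)-3,7-dimethylocta-2,6-dien-1-yl]-7-hydroxy-3-(4-hydroxy-2-methoxyphenyl)-2,3-dihydro-4H-chromen-4-one | COc1cc(O)ccc1[C@H]1COc2cc(O)c(C/C=C(\C)CCC=C(C)C)cc2C1=O | target

**Step count**

Total step count: 9. Longest linear sequence: 6 steps (steps 1, 3, 6, 7, 8, 9; the ring B branch through steps 4, 5, 6, 7, 8, 9 is equally long).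

**Steps most likely to fail**

Step 8 (Proposed new method). What may go wrong: poor facial selectivity in the proton transfer to the enolate, or amine-mediated enolisation of the product after it has formed, so that ring C closes but the enantiomeric purity is low. The fallback uses known chemistry, sets out from 12 and returns at 14.
- 12 is stirred with Et3N (0.2 equiv) in EtOAc at rt, which should close ring C without stereocontrol (6-endo oxa-Michael addition) to the racemic 7,4'-bis(triisopropylsilyloxy)-6-geranyl-2'-methoxyisoflavanone F1.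
- HCO2H/Et3N (5:2) and RuCl(p-cymene)[(S,S)-TsDPEN] (2 mol%) are then added at 40 °C. F1 racemises through its enol faster than it is reduced, so asymmetric transfer hydrogenation with dynamic kinetic resolution should funnel both enantiomers into the cis-(3S,4S)-isoflavan-4-ol F2. With this catalyst enantiomer, hydride delivery to the benzo-fused aryl ketone is expected to give 4S, and the aryl group ends up cis.
- Buffered Dess–Martin oxidation of F2 (DMP, NaHCO3, CH2Cl2, 0 °C) regenerates the C4 ketone without touching C3 and returns to 14.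

Step 3. What may go wrong: slow oxidative addition into the hindered, electron-rich C–Br bond, transfer of the geranyl group with allylic transposition or loss of the (E) geometry, or protodestannylation of 4 by the phenol. The fallback reverses the polarity of the coupling so that the geranyl unit enters as the electrophile; it sets out from 1 and returns at 5.
- Both phenols of 1 are protected (NaH, MOMCl, DMF, 0 °C) to give 5-bromo-2,4-bis(methoxymethoxy)benzaldehyde F3.
- Miyaura borylation (B2pin2, PdCl2(dppf), KOAc, dioxane, 80 °C) gives the pinacol boronate 2,4-bis(methoxymethoxy)-5-(4,4,5,5-tetramethyl-1,3,2-dioxaborolan-2-yl)benzaldehyde F4.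
- Suzuki–Miyaura coupling of F4 with geranyl bromide (Pd(PPh3)4, K3PO4, THF, 50 °C) should give 5-geranyl-2,4-bis(methoxymethoxy)benzaldehyde F5; the aryl group is delivered to the less substituted terminus of the (E)-configured π-geranyl palladium intermediate.
- Methanolysis of both acetals (2 M HCl, MeOH, 40 °C) gives 5-geranyl-2,4-dihydroxybenzaldehyde F6, and selective silylation of its 4-OH under the conditions of step 1 returns to 5.

Step 9. What may go wrong: enolisation at C3 during silyl cleavage, which erodes the configuration, or acid-promoted cyclisation of the geranyl chain onto the liberated 7-OH. The fallback moves the deprotection to the carbinol oxidation level, where C3 cannot enolise, and makes a neutral oxidation the last step; it sets out from 14 and returns at 15.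
- 14 is reduced with RuCl(p-cymene)[(S,S)-TsDPEN] and HCO2H/Et3N to the cis-(3S,4S)-isoflavan-4-ol F2. This is the matched catalyst, and it would also correct any minor enantiomer through dynamic kinetic resolution.
- TBAF (THF, 0 °C, pH 7 work-up) removes both silyl groups to give the cis-(3S,4S)-6-geranyl-3-(4-hydroxy-2-methoxyphenyl)chromane-4,7-diol F7.
- Activated MnO2 (EtOAc, rt) should then oxidise the benzylic C4 carbinol chemoselectively and give 15 directly.

Further compounds
F1 | step 8 | racemic 6-geranyl-3-{2-methoxy-4-[(triisopropylsilyl)oxy]phenyl}-7-[(triisopropylsilyl)oxy]-2,3-dihydro-4H-chromen-4-one | COc1cc(O[Si](C(C)C)(C(C)C)C(C)C)ccc1C1COc2cc(O[Si](C(C)C)(C(C)C)C(C)C)c(C/C=C(\C)CCC=C(C)C)cc2C1=O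
F2 | step 8 | cis-(3S,4S)-6-geranyl-3-{2-methoxy-4-[(triisopropylsilyl)oxy]phenyl}-7-[(triisopropylsilyl)oxy]chroman-4-ol | COc1cc(O[Si](C(C)C)(C(C)C)C(C)C)ccc1[C@H]1COc2cc(O[Si](C(C)C)(C(C)C)C(C)C)c(C/C=C(\C)CCC=C(C)C)cc2[C@H]1O
F3 | step 3 | 5-bromo-2,4-bis(methoxymethoxy)benzaldehyde | O=Cc1cc(Br)c(OCOC)cc1OCOC
F4 | step 3 | 2,4-bis(methoxymethoxy)-5-(4,4,5,5-tetramethyl-1,3,2-dioxaborolan-2-yl)benzaldehyde | O=Cc1cc(B2OC(C)(C)C(C)(C)O2)c(OCOC)cc1OCOC
F5 | step 3 | 5-[(2E)-3,7-dimethylocta-2,6-dien-1-yl]-2,4-bis(methoxymethoxy)benzaldehyde | O=Cc1cc(C/C=C(\C)CCC=C(C)C)c(OCOC)cc1OCOC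
F6 | step 3 | 5-[(2E)-3,7-dimethylocta-2,6-dien-1-yl]-2,4-dihydroxybenzaldehyde | O=Cc1cc(C/C=C(\C)CCC=C(C)C)c(O)cc1O
F7 | step 9 | cis-(3S,4S)-6-[(2E)-3,7-dimethylocta-2,6-dien-1-yl]-3-(4-hydroxy-2-methoxyphenyl)chromane-4,7-diol | COc1cc(O)ccc1[C@H]1COc2cc(O)c(C/C=C(\C)CCC=C(C)C)cc2[C@H]1O
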